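**Strategy.** Ring B is disconnected at C1'–C2'. Its four contiguous oxygenated carbons C2'–C5' are the four carbons of a squarate. C6'–H and C1' are the two carbons of an (E)-alkene attached to C3 of the preformed chroman (rings A/C). Heating a 4-alkenyl-4-hydroxycyclobutenone opens the four-membered ring and recloses it as benzenoid ring B in one operation, with every oxygen already in place. The precursor carries methoxy next to the carbinol carbon and tert-butoxy next to the ketone, so only O-3' is unmasked at the end. C3 is set beforehand by asymmetric hydrogenation of a 2H-chromene-3-carboxylic acid.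

Key step: step 11

Assumption (step 5): the ligand antipode used is the one that gives (R)-10. The sense of induction is to be verified on the first batch, and the mirror-image ligand is equally accessible.

Remark on descriptors: the spatial arrangement at C3 does not change after step 5. The descriptor reads R in 10 and 12 and S in all other compounds only because the CIP priorities change.

Step 1
Reactants: 1 2-methoxyresorcinol (2-methoxybenzene-1,3-diol)
Product: 3 2,4-dihydroxy-3-methoxybenzaldehyde, via aryl iminium salt 2 (not isolated)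
Conditions: POCl3 (1.2 equiv), DMF (1.5 equiv), MeCN, −15 °C to rt; then H2O, 50 °C
Reagents that add atoms: N,N-dimethylformamide, CN(C)C=O; water, O
Why: Vilsmeier–Haack formylation of a resorcinol, in which C4 (equivalent to C6 by symmetry) is ortho to one hydroxyl and para to the other and is thus the only strongly activated site, while the cationic iminium group of 2 blocks a second attack until hydrolysis releases the aldehyde.

Step 2
Reactants: 3 2,4-dihydroxy-3-methoxybenzaldehyde
Product: 4 4-(benzyloxy)-2-hydroxy-3-methoxybenzaldehyde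
Conditions: BnBr (1.05 equiv), KHCO3 (1.2 equiv), DMF, 40 °C
Reagents that add atoms: benzyl bromide, BrCc1ccccc1
Why: Chemoselective Williamson etherification, because the weak base ionises only the more acidic 4-OH (para to the formyl group) while the 2-OH is held in a hydrogen bond to the aldehyde oxygen.

Step 3
Reactants: 4 4-(benzyloxy)-2-hydroxy-3-methoxybenzaldehyde; 5 acrolein
Product: 8 7-(benzyloxy)-8-methoxy-2H-chromene-3-carbaldehyde, via oxa-Michael adduct 6 (not isolated), via cyclic aldol 7 (not isolated)
Conditions: K2CO3 (1 equiv), 1,4-dioxane, reflux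
Reagents that add atoms: none
Why: Domino oxa-Michael addition/intramolecular aldol condensation, a standard 2H-chromene synthesis from salicylaldehydes and enals, preferred to an amine-catalysed acrylate annulation because the para-alkoxy group makes this aryl aldehyde a sluggish Baylis–Hillman acceptor.

Step 4
Reactants: 8 7-(benzyloxy)-8-methoxy-2H-chromene-3-carbaldehyde
Product: 9 7-(benzyloxy)-8-methoxy-2H-chromene-3-carboxylic acid
Conditions: NaClO2, NaH2PO4, 2-methyl-2-butene, t-BuOH–THF–H2O, rt
Reagents that add atoms: sodium chlorite, [Na+].[O-]Cl=O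
Why: Pinnick oxidation converts enals into enoic acids without touching the conjugated alkene, and the alkene scavenger removes hypochlorous acid before it can chlorinate the electron-rich ring A.

Step 5
Reactants: 9 7-(benzyloxy)-8-methoxy-2H-chromene-3-carboxylic acid
Product: 10 (3R)-7-(benzyloxy)-8-methoxychromane-3-carboxylic acid
Conditions: [Ir(cod)(spiro phosphine–oxazoline, SIPHOX type)]BArF (1 mol %), H2 (6 atm), Et3N (0.5 equiv), MeOH, 45 °C
Reagents that add atoms: none
Why: Carboxylate-directed iridium-catalysed asymmetric hydrogenation of an α,β-unsaturated acid, a reaction class established for unsaturated heterocyclic acids of this type, in which the bound carboxylate and the chiral P,N ligand expose one face of C3=C4 so that hydrogen delivery sets C3 as R, and the homogeneous catalyst leaves the benzyl ether intact.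

Step 6
Reactants: 10 (3R)-7-(benzyloxy)-8-methoxychromane-3-carboxylic acid
Product: 11 [(3S)-7-(benzyloxy)-8-methoxychroman-3-yl]methanol
Conditions: BH3·THF (2 equiv), THF, 0 °C to rt; then H2O
Reagents that add atoms: none
Why: Chemoselective borane reduction of a carboxylic acid through its acyloxyborane proceeds without an enolisable intermediate, so C3 is untouched and all aryl ethers survive.

Step 7
Reactants: 11 [(3S)-7-(benzyloxy)-8-methoxychroman-3-yl]methanol
Product: 12 (3R)-7-(benzyloxy)-8-methoxychromane-3-carbaldehyde
Conditions: Dess–Martin periodinane (1.2 equiv), CH2Cl2, 0 °C to rt; crude aldehyde used at once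
Reagents that add atoms: none
Why: Dess–Martin oxidation stops at the aldehyde under amine-free conditions and so avoids the base that could racemise C3 by enolisation or by reversible β-elimination of the aryloxide.

Step 8
Reactants: 12 (3R)-7-(benzyloxy)-8-methoxychromane-3-carbaldehyde
Product: 13 (3S)-7-(benzyloxy)-3-[(E)-2-iodoethenyl]-8-methoxychromane
Conditions: CrCl2 (6 equiv), CHI3 (2 equiv), dioxane–THF (6:1), 0 °C to rt
Reagents that add atoms: iodoform, IC(I)I
Why: Takai iodoolefination, in which the gem-dichromium species adds to the aldehyde and elimination from the less crowded adduct favours the E-iodoalkene, particularly with α-branched aldehydes, while the non-basic medium spares the α-stereocentre C3.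

Step 9
Reactants: 14 dimethyl squarate
Product: 15 tert-butyl methyl squarate (3-tert-butoxy-4-methoxycyclobut-3-ene-1,2-dione)
Conditions: t-BuOLi (1.0 equiv), THF, −78 to 0 °C; aq NH4Cl
Reagents that add atoms: lithium tert-butoxide, CC(C)(C)[O-].[Li+]
Why: Vinylogous transesterification (conjugate addition–elimination) of a squarate ester, in which tert-butoxide expels the less basic methoxide and the first tert-butoxy group shields the neighbouring ring carbon, so one equivalent should stop mainly at the mixed diester, separable from 14 by chromatography.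

Step 10
Reactants: 13 (3S)-7-(benzyloxy)-3-[(E)-2-iodoethenyl]-8-methoxychromane; 15 tert-butyl methyl squarate
Product: 18 2-tert-butoxy-4-hydroxy-3-methoxy-4-{(E)-2-[(3S)-7-(benzyloxy)-8-methoxychroman-3-yl]ethenyl}cyclobut-2-en-1-one (both carbinol epimers), via vinyllithium 16 (not isolated), via lithium alkoxide 17 (not isolated)
Conditions: t-BuLi (2.05 equiv), Et2O, −78 °C; cannulate into 15 (1.2 equiv), THF, −78 °C; aq NH4Cl, −78 °C
Reagents that add atoms: none
Why: Iodine–lithium exchange with retention of alkene geometry followed by 1,2-addition of the alkenyllithium to a squarate ester, the standard entry to 4-alkenyl-4-hydroxycyclobutenones, where the tert-butoxy group turns away from the methoxy group and covers both faces of its own adjacent carbonyl, so attack goes to the carbonyl beside the methoxy-bearing carbon, and the new carbinol centre forms without control as two epimers that converge in step 11.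

Step 11
Reactants: 18 2-tert-butoxy-4-hydroxy-3-methoxy-4-{(E)-2-[(3S)-7-(benzyloxy)-8-methoxychroman-3-yl]ethenyl}cyclobut-2-en-1-one
Product: 21 2-[(3S)-7-(benzyloxy)-8-methoxychroman-3-yl]-6-tert-butoxy-5-methoxybenzene-1,4-diol (isoflavan with free 2'- and 5'-OH), via dienylketene 19 (not isolated), via cyclohexadienone 20 (not isolated)
Conditions: degassed toluene (0.02 M), 110 °C, Ar, sealed vessel; concentrated under Ar and used crude
Reagents that add atoms: none
Why: Heating triggers conrotatory 4π opening of the cyclobutenone by cleavage of the bond between the ketone carbon and the carbinol carbon to give dienylketene 19, whose ketene carbon bonds to the alkene carbon carrying the chromanyl group (new C1'–C2' bond) to give cyclohexadienone 20, and enolisation of 20 delivers hydroquinone 21. The closest known reaction type is the Moore rearrangement, the thermal ring expansion of squarate-derived 4-alkenyl-4-hydroxycyclobutenones to oxygenated hydroquinones, which also tolerates tert-butoxy substituents. Ring B closes by a thermal disrotatory 6π electrocyclisation of the ketene–diene array and is made irreversible by aromatisation. No stereocentre is created, since the carbinol centre of 18 and the transient sp3 C1' of 20 both become sp2, and C3 lies outside the reacting π system under neutral aprotic conditions, so its configuration is retained. The step needs torquoselectivity, secured by the hydroxyl donor, which rotates outward and so places the alkenyl group cis to the ketene, and it needs the E alkene, which keeps C3–H out of reach of the diene terminus and thereby excludes a 1,5-hydrogen shift. The atom map follows from constitution (ketone C to C2', C–Ot-Bu to C3', C–OMe to C4', carbinol C to C5', vinyl CH to C6'), and exclusion of oxygen keeps 21 from oxidising.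

Step 12
Reactants: 21 2-[(3S)-7-(benzyloxy)-8-methoxychroman-3-yl]-6-tert-butoxy-5-methoxybenzene-1,4-diol
Product: 22 (3S)-7-(benzyloxy)-3-(3-tert-butoxy-2,4,5-trimethoxyphenyl)-8-methoxychromane
Conditions: MeI (6 equiv), K2CO3 (5 equiv), degassed DMF, rt to 40 °C, Ar
Reagents that add atoms: iodomethane, CI
Why: Double Williamson O-methylation, in which the small electrophile in a polar aprotic solvent also reaches the flanked 2'-phenoxide, the tert-butyl and benzyl ethers are inert to carbonate, and argon protects the hydroquinone anions from oxidation.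

Step 13
Reactants: 22 (3S)-7-(benzyloxy)-3-(3-tert-butoxy-2,4,5-trimethoxyphenyl)-8-methoxychromane
Product: 23 (3S)-3-(3-hydroxy-2,4,5-trimethoxyphenyl)-8-methoxychroman-7-ol (target)
Conditions: BCl3 (5 equiv), pentamethylbenzene (5 equiv), CH2Cl2, −78 °C; then H2O
Reagents that add atoms: none
Why: Lewis-acid ether cleavage with a cation scavenger, since at −78 °C BCl3 ionises only the ethers that leave as stabilised cations (tert-butyl and benzyl), pentamethylbenzene captures the benzyl cation before it can alkylate the electron-rich rings, and the methyl ethers and the chroman C2–O bond require much higher temperatures.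

**Compound list**

1 | 2-methoxyresorcinol | COc1c(O)cccc1O | starting material
2 | [(2,4-dihydroxy-3-methoxyphenyl)methylidene]dimethyliminium dichlorophosphate | COc1c(O)ccc(C=[N+](C)C)c1O.[O-]P(=O)(Cl)Cl | intermediate (not isolated)
3 | 2,4-dihydroxy-3-methoxybenzaldehyde | COc1c(O)ccc(C=O)c1O | intermediate
4 | 4-(benzyloxy)-2-hydroxy-3-methoxybenzaldehyde | COc1c(OCc2ccccc2)ccc(C=O)c1O | intermediate
5 | acrolein | C=CC=O | starting material
6 | 4-(benzyloxy)-3-methoxy-2-(3-oxopropoxy)benzaldehyde | O=CCCOc1c(C=O)ccc(OCc2ccccc2)c1OC | intermediate (not isolated)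
7 | 7-(benzyloxy)-4-hydroxy-8-methoxychromane-3-carbaldehyde (stereoisomer mixture) | O=CC1COc2c(ccc(OCc3ccccc3)c2OC)C1O | intermediate (not isolated)
8 | 7-(benzyloxy)-8-methoxy-2H-chromene-3-carbaldehyde | O=CC1=Cc2ccc(OCc3ccccc3)c(OC)c2OC1 | intermediate
9 | 7-(benzyloxy)-8-methoxy-2H-chromene-3-carboxylic acid | OC(=O)C1=Cc2ccc(OCc3ccccc3)c(OC)c2OC1 | intermediate
10 | (3R)-7-(benzyloxy)-8-methoxychromane-3-carboxylic acid | OC(=O)[C@H]1COc2c(ccc(OCc3ccccc3)c2OC)C1 | intermediate
11 | [(3S)-7-(benzyloxy)-8-methoxychroman-3-yl]methanol | OC[C@H]1COc2c(ccc(OCc3ccccc3)c2OC)C1 | intermediate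
12 | (3R)-7-(benzyloxy)-8-methoxychromane-3-carbaldehyde | O=C[C@H]1COc2c(ccc(OCc3ccccc3)c2OC)C1 | intermediate
13 | (3S)-7-(benzyloxy)-3-[(E)-2-iodoethenyl]-8-methoxychromane | I/C=C/[C@H]1COc2c(ccc(OCc3ccccc3)c2OC)C1 | intermediate
14 | dimethyl squarate | COC1=C(OC)C(=O)C1=O | starting material
15 | tert-butyl methyl squarate | COC1=C(OC(C)(C)C)C(=O)C1=O | intermediate
16 | (E)-2-[(3S)-7-(benzyloxy)-8-methoxychroman-3-yl]ethenyllithium | [Li]/C=C/[C@H]1COc2c(ccc(OCc3ccccc3)c2OC)C1 | intermediate (not isolated)
17 | lithium alkoxide of 18 (both epimers) | [Li+].[O-]C1(/C=C/[C@H]2COc3c(ccc(OCc4ccccc4)c3OC)C2)C(OC)=C(OC(C)(C)C)C1=O | intermediate (not isolated)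
18 | 2-tert-butoxy-4-hydroxy-3-methoxy-4-{(E)-2-[(3S)-7-(benzyloxy)-8-methoxychroman-3-yl]ethenyl}cyclobut-2-en-1-one (both carbinol epimers) | O=C1C(OC(C)(C)C)=C(OC)C1(O)/C=C/[C@H]1COc2c(ccc(OCc3ccccc3)c2OC)C1 | intermediate (key-step precursor)
19 | dienylketene, alkenyl group cis to the ketene, distal alkene E | O=C=C(OC(C)(C)C)/C(OC)=C(O)\C=C\[C@H]1COc2c(ccc(OCc3ccccc3)c2OC)C1 | intermediate (not isolated)
20 | 6-[(3S)-7-(benzyloxy)-8-methoxychroman-3-yl]-2-tert-butoxy-4-hydroxy-3-methoxycyclohexa-2,4-dien-1-one | O=C1C(OC(C)(C)C)=C(OC)C(O)=CC1[C@H]1COc2c(ccc(OCc3ccccc3)c2OC)C1 | intermediate (not isolated)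
21 | 2-[(3S)-7-(benzyloxy)-8-methoxychroman-3-yl]-6-tert-butoxy-5-methoxybenzene-1,4-diol | COc1c(O)cc([C@H]2COc3c(ccc(OCc4ccccc4)c3OC)C2)c(O)c1OC(C)(C)C | intermediate (key-step product)
22 | (3S)-7-(benzyloxy)-3-(3-tert-butoxy-2,4,5-trimethoxyphenyl)-8-methoxychromane | COc1cc([C@H]2COc3c(ccc(OCc4ccccc4)c3OC)C2)c(OC)c(OC(C)(C)C)c1OC | intermediate
23 | (3S)-3-(3-hydroxy-2,4,5-trimethoxyphenyl)-8-methoxychroman-7-ol | COc1cc([C@H]2COc3c(ccc(O)c3OC)C2)c(OC)c(O)c1OC | target

**Total step count:** 13. **Longest linear sequence:** 12 (steps 1–8 and 10–13). Step 9 is a one-step side branch.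

**Steps most likely to fail**

**Step 11.** The ketene may be consumed before it cyclises, through capture by adventitious nucleophiles or through oligomerisation while closure at the branched alkene terminus is slow. The tert-butyl group may be lost thermally as isobutene, or the product may oxidise in air.

The fallback makes the same C1'–C2' bond from the alkyne analogue and sets out from aldehyde 12. Ramirez dibromoolefination (CBr4, PPh3, CH2Cl2, 0 °C) would give the 1,1-dibromoalkene F1. Treatment with n-BuLi (2 equiv, THF, −78 °C, Corey–Fuchs) converts it into the lithium acetylide F2. This is added to squarate 15 under the same steric control to give the 4-alkynyl-4-hydroxycyclobutenone F3. That compound should rearrange already near 80 °C (MeCN or toluene) by ring opening, six-membered diradical closure and hydrogen transfer to the air-stable 1,4-benzoquinone F4. Reduction with Na2S2O4 (THF–H2O) rejoins the route at hydroquinone 21.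

**Step 10.** The site selectivity between the two squarate carbonyl groups may erode, or material may be lost by proton transfer to the vinyllithium.

The fallback sets out from vinyl iodide 13 (through 16) and uses commercial, symmetrical diisopropyl squarate, for which no site question exists. The adduct is methylated in the same flask with MeOTf to give the 4-methoxy-2,3-diisopropoxycyclobutenone F5. NaOMe in MeOH then exchanges only the alkoxy group at C3, the sole alkoxy carbon β to the ketone, by conjugate addition–elimination on the vinylogous ester. This gives the 2-isopropoxy-3,4-dimethoxycyclobutenone F6, so the ether positions follow from constitution and not from size. Thermolysis as in step 11 would give the 2'-phenol F7 with 5'-OMe already present. MeI/K2CO3 gives the 3'-isopropyl ether F8. BCl3/pentamethylbenzene (−78 to 0 °C) removes isopropyl and benzyl, and the route is rejoined at target 23.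

**Step 8 (with the aldehyde from step 7).** C3 may lose configurational integrity by enolisation or by reversible β-elimination of the aryloxide, and control of the alkene geometry may be insufficient.

The fallback sets out from the achiral enal 8 and creates C3 last. Takai iodoolefination of 8, which has no stereocentre to lose, would give the dienyl iodide F9. Treatment with t-BuLi gives the dienyllithium F10, and addition to 15 gives the dienyl carbinol F11. Thermolysis closes ring B on the proximal alkene to give the isoflav-3-ene hydroquinone F12, and MeI/K2CO3 gives the isoflav-3-ene tetraether F13. Iridium–phosphine-oxazoline-catalysed asymmetric hydrogenation of this 3-aryl-2H-chromene then rejoins the route at 22. This variant is held in reserve because it moves the stereodefining step onto a late, hindered trisubstituted alkene.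

**Further compounds**

F1 | step 11 | (3S)-7-(benzyloxy)-3-(2,2-dibromoethenyl)-8-methoxychromane | BrC(Br)=C[C@H]1COc2c(ccc(OCc3ccccc3)c2OC)C1
F2 | step 11 | lithium [(3S)-7-(benzyloxy)-8-methoxychroman-3-yl]acetylide | [Li]C#C[C@H]1COc2c(ccc(OCc3ccccc3)c2OC)C1
F3 | step 11 | 4-{[(3S)-7-(benzyloxy)-8-methoxychroman-3-yl]ethynyl}-2-tert-butoxy-4-hydroxy-3-methoxycyclobut-2-en-1-one | O=C1C(OC(C)(C)C)=C(OC)C1(O)C#C[C@H]1COc2c(ccc(OCc3ccccc3)c2OC)C1
F4 | step 11 | 5-[(3S)-7-(benzyloxy)-8-methoxychroman-3-yl]-3-tert-butoxy-2-methoxycyclohexa-2,5-diene-1,4-dione | O=C1C=C([C@H]2COc3c(ccc(OCc4ccccc4)c3OC)C2)C(=O)C(OC(C)(C)C)=C1OC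
F5 | step 10 | 4-{(E)-2-[(3S)-7-(benzyloxy)-8-methoxychroman-3-yl]ethenyl}-2,3-diisopropoxy-4-methoxycyclobut-2-en-1-one | O=C1C(OC(C)C)=C(OC(C)C)C1(OC)/C=C/[C@H]1COc2c(ccc(OCc3ccccc3)c2OC)C1
F6 | step 10 | 4-{(E)-2-[(3S)-7-(benzyloxy)-8-methoxychroman-3-yl]ethenyl}-2-isopropoxy-3,4-dimethoxycyclobut-2-en-1-one | O=C1C(OC(C)C)=C(OC)C1(OC)/C=C/[C@H]1COc2c(ccc(OCc3ccccc3)c2OC)C1
F7 | step 10 | 6-[(3S)-7-(benzyloxy)-8-methoxychroman-3-yl]-2-isopropoxy-3,4-dimethoxyphenol | COc1cc([C@H]2COc3c(ccc(OCc4ccccc4)c3OC)C2)c(O)c(OC(C)C)c1OC
F8 | step 10 | (3S)-7-(benzyloxy)-3-(3-isopropoxy-2,4,5-trimethoxyphenyl)-8-methoxychromane | COc1cc([C@H]2COc3c(ccc(OCc4ccccc4)c3OC)C2)c(OC)c(OC(C)C)c1OC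
F9 | step 8 | 7-(benzyloxy)-3-[(E)-2-iodoethenyl]-8-methoxy-2H-chromene | I/C=C/C1=Cc2ccc(OCc3ccccc3)c(OC)c2OC1
F10 | step 8 | (E)-2-[7-(benzyloxy)-8-methoxy-2H-chromen-3-yl]ethenyllithium | [Li]/C=C/C1=Cc2ccc(OCc3ccccc3)c(OC)c2OC1
F11 | step 8 | 4-{(E)-2-[7-(benzyloxy)-8-methoxy-2H-chromen-3-yl]ethenyl}-2-tert-butoxy-4-hydroxy-3-methoxycyclobut-2-en-1-one | O=C1C(OC(C)(C)C)=C(OC)C1(O)/C=C/C1=Cc2ccc(OCc3ccccc3)c(OC)c2OC1
F12 | step 8 | 2-[7-(benzyloxy)-8-methoxy-2H-chromen-3-yl]-6-tert-butoxy-5-methoxybenzene-1,4-diol | COc1c(O)cc(C2=Cc3ccc(OCc4ccccc4)c(OC)c3OC2)c(O)c1OC(C)(C)C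
F13 | step 8 | 7-(benzyloxy)-3-(3-tert-butoxy-2,4,5-trimethoxyphenyl)-8-methoxy-2H-chromene | COc1cc(C2=Cc3ccc(OCc4ccccc4)c(OC)c3OC2)c(OC)c(OC(C)(C)C)c1OC
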